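**Retrosynthetic overview**

1. Feature: in ring C (pyranone, O1', C2'–C6') the carbon C3' that is bonded to C8 of ring A lies between the two acyl carbons C2' and C4'. It is a malonate carbon, so it can be placed on C8 (flanked by C7 and by the peri carbon C1 of ring B) before ring C exists.
2. Ring C is closed last: C4'–C5' and O1'–C2' from arylmalonyl dichloride 18 and silyloxydiene 20 (which carries ring D). Then the C7 acetate is taken to the aldehyde and three methyl ethers are cleaved.
3. The malonate reaches C8 by palladium-catalysed arylation of bromide 14. C7 is hydroxymethylated by ortho-lithiation and C8 is brominated by electrophilic substitution of the catechol dimethyl ether.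
4. Ring A is grown on ring B of (+)-menthone: bromoformylation (C5 and the C8a bromide), Negishi coupling (C6–C8 chain), carbene acyloin closure C5–C6, oxidation to the catechol.
5. Ring order: B (chiral pool, both stereocentres) → A → C; ring D arrives with fragment 20.

Key step: step 14

Remark: the tetralin is numbered C1 (isopropyl), C4 (methyl), C4a, C5–C8, C8a; ring A is the benzene ring, ring B the saturated ring, ring C the pyranone, ring D the phenol ring. (+)-Menthol is taken as the (1S,2R,5S) enantiomer, whose isopropyl and methyl carbons map onto (1R,4S) of the target.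
Remark: the C8–C3' axis carries no configurational label in the target, so it is treated as not configurationally defined and no step is asked to control it.

**Route**

Step 1
Reactants: 1 (+)-menthol
Product: 2 (+)-menthone, (2R,5S)-2-isopropyl-5-methylcyclohexan-1-one
Conditions: NaOCl (aq), AcOH, 15–25 °C
Reagents that add atoms: none
Why: Hypochlorite oxidation of a secondary alcohol under weakly acidic conditions gives the ketone without change at the two stereocentres, and the short, cool reaction leaves little time for epimerisation α to the new carbonyl.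

Step 2
Reactants: 2 (+)-menthone
Product: 3 (3R,6S)-2-bromo-3-isopropyl-6-methylcyclohex-1-ene-1-carbaldehyde
Conditions: PBr3, DMF, CHCl3, 0 °C → rt; then H2O
Reagents that add atoms: N,N-dimethylformamide CN(C)C=O; phosphorus tribromide BrP(Br)Br; water O
Why: Vilsmeier–Haack–Arnold bromoformylation: the enol toward the unsubstituted α-CH2 is formylated by the bromoiminium salt and the carbonyl carbon becomes the vinyl bromide, so the isopropyl-bearing carbon is not formylated and should keep its configuration as long as the mixture is kept cold enough to outrun acid-mediated epimerisation.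

Step 3
Reactants: 3 bromo enal; 4 [2-(1,3-dioxolan-2-yl)ethyl]zinc bromide (commercial THF solution)
Product: 5 (3R,6S)-2-[2-(1,3-dioxolan-2-yl)ethyl]-3-isopropyl-6-methylcyclohex-1-ene-1-carbaldehyde
Conditions: Pd(OAc)2 (2 mol %), SPhos (4 mol %), THF, 25 → 45 °C
Reagents that add atoms: none
Why: Negishi coupling of an activated β-bromo enal with a primary alkylzinc bromide, which does not add to the aldehyde, while the biaryl phosphine favours reductive elimination over β-hydride loss at the tetrasubstituted alkene.

Step 4
Reactants: 5 enal dioxolane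
Product: 6 (3R,6S)-3-isopropyl-6-methyl-2-(3-oxopropyl)cyclohex-1-ene-1-carbaldehyde
Conditions: AcOH–THF–H2O (3:1:1), 40 °C
Reagents that add atoms: water O
Why: Mild acid hydrolysis of the dioxolane frees the aliphatic aldehyde; the enal and the allylic stereocentre tolerate dilute acetic acid.

Step 5
Reactants: 6 dialdehyde
Product: 7 (1R,4S)-5-hydroxy-1-isopropyl-4-methyl-1,2,3,4,7,8-hexahydronaphthalen-6(5H)-one (both C5 epimers)
Conditions: 3-benzyl-5-(2-hydroxyethyl)-4-methylthiazolium chloride (20 mol %), Et3N (30 mol %), dioxane (0.02 M), 70 °C, N2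
Reagents that add atoms: none
Why: Thiazolium-carbene acyloin (benzoin) condensation: the carbene adduct of the unhindered aliphatic aldehyde acts as acyl anion and adds to the enal carbonyl in a six-membered closure that forms C5–C6; the carbinol centre forms as a mixture and is erased in step 6.

Step 6
Reactants: 7 α-ketol
Product: 9 (1R,4S)-5,6-dihydroxy-1-isopropyl-4-methyltetralin, via 1,2-diketone 8 (not isolated)
Conditions: (COCl)2, DMSO, CH2Cl2, −78 °C; Et3N, −78 °C → rt
Reagents that add atoms: none
Why: Swern oxidation of the α-ketol gives 1,2-diketone 8, a tautomer of the catechol, and the triethylamine present after the oxidant is spent moves two protons to aromatise ring A, so the free catechol should not meet the oxidant.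

Step 7
Reactants: 9 catechol
Product: 10 (1R,4S)-1-isopropyl-5,6-dimethoxy-4-methyltetralin
Conditions: MeI, K2CO3, DMF, rt
Reagents that add atoms: iodomethane CI
Why: Williamson O-methylation of both phenols; carbonate is too weak a base to touch the benzylic stereocentres.

Step 8
Reactants: 10 dimethyl ether
Product: 13 (1R,4S)-7-(acetoxymethyl)-1-isopropyl-5,6-dimethoxy-4-methyltetralin, via C7 aryllithium 11 (not isolated), via lithium alkoxide 12 (not isolated)
Conditions: n-BuLi, TMEDA, Et2O, 0 °C → rt; (CH2O)n, 0 °C → rt; Ac2O, 0 °C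
Reagents that add atoms: formaldehyde (from paraformaldehyde) C=O; acetic anhydride CC(=O)OC(C)=O
Why: Directed ortho-metalation: C7 is the only position ortho to a methoxy group, so lithiation occurs there, the aryllithium is hydroxymethylated by formaldehyde and the lithium alkoxide is acetylated in the same flask.

Step 9
Reactants: 13 benzylic acetate
Product: 14 (1R,4S)-7-(acetoxymethyl)-8-bromo-1-isopropyl-5,6-dimethoxy-4-methyltetralin
Conditions: NBS, MeCN, 0 °C → rt, dark
Reagents that add atoms: N-bromosuccinimide O=C1CCC(=O)N1Br
Why: Electrophilic aromatic bromination at C8, the only unsubstituted position of ring A and para to the C5 methoxy group; polar solvent and exclusion of light suppress benzylic radical bromination.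

Step 10
Reactants: 14 aryl bromide; 15 di-tert-butyl malonate
Product: 16 di-tert-butyl 2-[(1R,4S)-7-(acetoxymethyl)-1-isopropyl-5,6-dimethoxy-4-methyltetralin-8-yl]malonate
Conditions: Pd(OAc)2 (5 mol %), P(tBu)3·HBF4 (10 mol %), K3PO4, PhMe, 100 °C
Reagents that add atoms: none
Why: Palladium-catalysed α-arylation of a malonate: the bulky, electron-rich P(tBu)3 supports oxidative addition and C–C reductive elimination at a di-ortho-substituted aryl bromide, and the weak phosphate base spares the acetate.

Step 11
Reactants: 16 di-tert-butyl arylmalonate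
Product: 17 2-[(1R,4S)-7-(acetoxymethyl)-1-isopropyl-5,6-dimethoxy-4-methyltetralin-8-yl]malonic acid
Conditions: TFA–CH2Cl2 (1:4), 0 °C → rt
Reagents that add atoms: none
Why: Acidolysis of the tert-butyl esters by loss of isobutene; the benzylic acetate should survive the short, cold exposure because its ortho methoxy group is twisted out of conjugation, and arylmalonic acids do not decarboxylate at this temperature.

Step 12
Reactants: 17 arylmalonic acid
Product: 18 2-[(1R,4S)-7-(acetoxymethyl)-1-isopropyl-5,6-dimethoxy-4-methyltetralin-8-yl]malonyl dichloride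
Conditions: (COCl)2, DMF (cat.), CH2Cl2, 0 °C → rt
Reagents that add atoms: oxalyl chloride O=C(Cl)C(Cl)=O
Why: Acid chloride formation with oxalyl chloride under catalysis by DMF; the by-products are gases and the acetate and methyl ethers are inert.

Step 13
Reactants: 19 (E)-4-(4-methoxyphenyl)but-3-en-2-one
Product: 20 (E)-1-(4-methoxyphenyl)-3-(trimethylsilyloxy)buta-1,3-diene
Conditions: TMSOTf, Et3N, Et2O, 0 °C
Reagents that add atoms: trimethylsilyl trifluoromethanesulfonate C[Si](C)(C)OS(=O)(=O)C(F)(F)F
Why: Soft enolisation and O-silylation: the methyl group is the only enolisable position, so a single 2-silyloxydiene forms and the E-styryl alkene is untouched.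

Step 14
Reactants: 18 arylmalonyl dichloride; 20 silyloxydiene
Product: 22 3-[(1R,4S)-7-(acetoxymethyl)-1-isopropyl-5,6-dimethoxy-4-methyltetralin-8-yl]-4-hydroxy-6-[(E)-4-methoxystyryl]-2H-pyran-2-one, via aryl(chlorocarbonyl)ketene 21 (not isolated)
Conditions: PhMe, 80 °C, N2 sweep (−HCl); then 20, 0 → 50 °C
Reagents that add atoms: none
Why: Thermal loss of HCl from 18 gives aryl(chlorocarbonyl)ketene 21, whose central ketene carbon is attacked by the terminal CH2 of the silyl dienol ether (C4'–C5'), and chloride then removes the silyl group to leave an enolised 3,5-dioxo acid chloride. The C6' enol oxygen acylates the remaining acid chloride in a 6-exo-trig closure (O1'–C2'), and enolisation of the C4' ketone gives the 4-hydroxy-2-pyranone ring C. The closest known reaction type is the condensation of substituted malonyl dichlorides or (chlorocarbonyl)ketenes with trimethylsilyl enol ethers or enolisable ketones to 3-substituted 4-hydroxy-2-pyranones. No stereocentre is formed, and the two existing ones are remote sp3 carbons that the neutral conditions do not touch. The step needs C-acylation at the diene terminus instead of O-acylation or attack at the styryl carbons; the enol ether polarity puts the nucleophilic site on the terminal carbon, the absence of base keeps the silyl group on oxygen until the C–C bond has formed, and the E alkene has no enolisable position. Because C3' already sits on C8 as a malonate carbon, no bond is made at the crowded position, and the flanking C7 and C1 substituents shield the ketene from dimerisation.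

Step 15
Reactants: 22 pyranone acetate
Product: 23 4-hydroxy-3-[(1R,4S)-7-(hydroxymethyl)-1-isopropyl-5,6-dimethoxy-4-methyltetralin-8-yl]-6-[(E)-4-methoxystyryl]-2H-pyran-2-one
Conditions: K2CO3, MeOH, 0 °C → rt; then dilute aqueous acid
Reagents that add atoms: none
Why: Base-catalysed transesterification of the acetate; the pyranone is present as its delocalised 4-oxido anion, which shields the lactone from methoxide.

Step 16
Reactants: 23 benzylic alcohol
Product: 24 (1R,4S)-8-{4-hydroxy-6-[(E)-4-methoxystyryl]-2-oxo-2H-pyran-3-yl}-1-isopropyl-5,6-dimethoxy-4-methyltetralin-7-carbaldehyde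
Conditions: MnO2, CH2Cl2, rt
Reagents that add atoms: none
Why: MnO2 oxidises the benzylic alcohol selectively to the aldehyde without over-oxidation and leaves the styryl alkene, the methyl ethers and the enolised pyranone alone.

Step 17
Reactants: 24 tri-O-methyl aldehyde
Product: 25 heimiomycin A
Conditions: BBr3, CH2Cl2, −78 → 0 °C; then H2O
Reagents that add atoms: none
Why: Lewis-acid ether cleavage: BBr3 complexes each aryl methyl ether and bromide removes the methyl group by SN2, while aldehyde, lactone and E-alkene are only coordinated and are released on hydrolysis, so the target should form with both stereocentres unchanged.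

**Compound list**

1 | (+)-menthol, (1S,2R,5S)-2-isopropyl-5-methylcyclohexan-1-ol | CC(C)[C@H]1CC[C@H](C)C[C@@H]1O | starting material
2 | (+)-menthone, (2R,5S)-2-isopropyl-5-methylcyclohexan-1-one | CC(C)[C@H]1CC[C@H](C)CC1=O | intermediate
3 | (3R,6S)-2-bromo-3-isopropyl-6-methylcyclohex-1-ene-1-carbaldehyde | CC(C)[C@H]1CC[C@H](C)C(C=O)=C1Br | intermediate
4 | [2-(1,3-dioxolan-2-yl)ethyl]zinc bromide | Br[Zn]CCC1OCCO1 | starting material
5 | (3R,6S)-2-[2-(1,3-dioxolan-2-yl)ethyl]-3-isopropyl-6-methylcyclohex-1-ene-1-carbaldehyde | CC(C)[C@H]1CC[C@H](C)C(C=O)=C1CCC1OCCO1 | intermediate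
6 | (3R,6S)-3-isopropyl-6-methyl-2-(3-oxopropyl)cyclohex-1-ene-1-carbaldehyde | CC(C)[C@H]1CC[C@H](C)C(C=O)=C1CCC=O | intermediate
7 | (1R,4S)-5-hydroxy-1-isopropyl-4-methyl-1,2,3,4,7,8-hexahydronaphthalen-6(5H)-one, C5 epimers | CC(C)[C@H]1CC[C@H](C)C2=C1CCC(=O)C2O | intermediate
8 | (1R,4S)-1-isopropyl-4-methyl-1,2,3,4,7,8-hexahydronaphthalene-5,6-dione (not isolated) | CC(C)[C@H]1CC[C@H](C)C2=C1CCC(=O)C2=O | intermediate
9 | (1R,4S)-5,6-dihydroxy-1-isopropyl-4-methyltetralin | CC(C)[C@H]1CC[C@H](C)c2c(O)c(O)ccc21 | intermediate
10 | (1R,4S)-1-isopropyl-5,6-dimethoxy-4-methyltetralin | CC(C)[C@H]1CC[C@H](C)c2c(OC)c(OC)ccc21 | intermediate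
11 | C7-lithio derivative of 10 (not isolated) | CC(C)[C@H]1CC[C@H](C)c2c(OC)c(OC)c([Li])cc21 | intermediate
12 | lithium alkoxide of the C7 hydroxymethyl compound (not isolated) | CC(C)[C@H]1CC[C@H](C)c2c(OC)c(OC)c(CO[Li])cc21 | intermediate
13 | (1R,4S)-7-(acetoxymethyl)-1-isopropyl-5,6-dimethoxy-4-methyltetralin | CC(C)[C@H]1CC[C@H](C)c2c(OC)c(OC)c(COC(C)=O)cc21 | intermediate
14 | (1R,4S)-7-(acetoxymethyl)-8-bromo-1-isopropyl-5,6-dimethoxy-4-methyltetralin | CC(C)[C@H]1CC[C@H](C)c2c(OC)c(OC)c(COC(C)=O)c(Br)c21 | intermediate
15 | di-tert-butyl malonate | CC(C)(C)OC(=O)CC(=O)OC(C)(C)C | starting material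
16 | di-tert-butyl C8-arylmalonate | CC(C)[C@H]1CC[C@H](C)c2c(OC)c(OC)c(COC(C)=O)c(C(C(=O)OC(C)(C)C)C(=O)OC(C)(C)C)c21 | intermediate
17 | C8-arylmalonic acid | CC(C)[C@H]1CC[C@H](C)c2c(OC)c(OC)c(COC(C)=O)c(C(C(=O)O)C(=O)O)c21 | intermediate
18 | C8-arylmalonyl dichloride | CC(C)[C@H]1CC[C@H](C)c2c(OC)c(OC)c(COC(C)=O)c(C(C(Cl)=O)C(Cl)=O)c21 | intermediate
19 | (E)-4-(4-methoxyphenyl)but-3-en-2-one | COc1ccc(/C=C/C(C)=O)cc1 | starting material
20 | (E)-1-(4-methoxyphenyl)-3-(trimethylsilyloxy)buta-1,3-diene | C=C(O[Si](C)(C)C)/C=C/c1ccc(OC)cc1 | intermediate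
21 | aryl(chlorocarbonyl)ketene (not isolated) | CC(C)[C@H]1CC[C@H](C)c2c(OC)c(OC)c(COC(C)=O)c(C(=C=O)C(Cl)=O)c21 | intermediate
22 | 3-aryl-4-hydroxy-6-[(E)-4-methoxystyryl]-2-pyranone, C7 acetoxymethyl | CC(C)[C@H]1CC[C@H](C)c2c(OC)c(OC)c(COC(C)=O)c(-c3c(O)cc(/C=C/c4ccc(OC)cc4)oc3=O)c21 | intermediate
23 | C7 hydroxymethyl pyranone | CC(C)[C@H]1CC[C@H](C)c2c(OC)c(OC)c(CO)c(-c3c(O)cc(/C=C/c4ccc(OC)cc4)oc3=O)c21 | intermediate
24 | C7 aldehyde, tri-O-methyl heimiomycin A | CC(C)[C@H]1CC[C@H](C)c2c(OC)c(OC)c(C=O)c(-c3c(O)cc(/C=C/c4ccc(OC)cc4)oc3=O)c21 | intermediate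
25 | heimiomycin A | CC(C)[C@H]1CC[C@H](C)c2c(O)c(O)c(C=O)c(-c3c(O)cc(/C=C/c4ccc(O)cc4)oc3=O)c21 | target

**Step count**

Total: 17 steps. Longest linear sequence: 16 steps (steps 1–12 and 14–17, from (+)-menthol); step 13 is the one-step side branch to diene 20.

**Steps most likely to fail**

1. Step 10. The crowded arylpalladium bromide at C8 may not take up the bulky malonate as a carbon-bound enolate, so that reductive elimination stalls and hydrodebromination or catalyst decay takes over. The fallback sets out from bromide 14 and builds the malonate in two stages with a small nucleophile. Coupling with the Reformatsky reagent BrZnCH2CO2tBu (Pd(dba)2, XPhos, THF, 60 °C) should give tert-butyl arylacetate F1. C-carboxylation of its lithium enolate (LiHMDS, Boc2O, THF, −78 °C, base added to the mixture of ester and Boc2O so that the enolate is trapped before it can reach the neighbouring acetate) then gives malonate 16, where the route is rejoined.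

2. Step 14. The HCl set free may strip the silyl group from the acid-sensitive styryl dienol ether before C-acylation, and the electron-rich diene may then oligomerise or undergo cycloaddition with the ketene in place of the acylation–lactonisation sequence. The fallback sets out from dichloride 18 and moves the styryl alkene formation behind the ring closure. Condensation of 18 with commercial 2-(trimethylsilyloxy)propene under the conditions of step 14 should give 6-methylpyranone F2. O-Methylation (Me2SO4, K2CO3, acetone) gives 4-methoxypyranone F3. Condensation of its vinylogously acidic 6-methyl group with 4-methoxybenzaldehyde (Mg(OMe)2, MeOH, reflux), which also removes the acetate, gives styryl alcohol F4. MnO2 (CH2Cl2) gives aldehyde F5, and BBr3 (CH2Cl2, −78 → 0 °C), now cleaving four methyl ethers, comes back to the route at target 25.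

3. Step 5. Under the amine base the enolisable aldehyde may undergo intramolecular aldol condensation onto the enal faster than the carbene adds, which would close a five-membered ring in place of the C5–C6 acyloin bond. The fallback sets out from dialdehyde 6 and closes the same bond reductively. SmI2 (THF, t-BuOH, −78 °C → rt) should effect pinacol cyclisation to cis-diol F6. Double Swern oxidation ((COCl)2, DMSO, CH2Cl2, −78 °C; Et3N) then gives diketone 8 and, by tautomerisation, catechol 9, where the route is rejoined.

**Further compounds**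

F1 | step 10 | tert-butyl 2-[(1R,4S)-7-(acetoxymethyl)-1-isopropyl-5,6-dimethoxy-4-methyltetralin-8-yl]acetate | CC(C)[C@H]1CC[C@H](C)c2c(OC)c(OC)c(COC(C)=O)c(CC(=O)OC(C)(C)C)c21
F2 | step 14 | 3-aryl-4-hydroxy-6-methyl-2-pyranone, C7 acetoxymethyl | CC(C)[C@H]1CC[C@H](C)c2c(OC)c(OC)c(COC(C)=O)c(-c3c(O)cc(C)oc3=O)c21
F3 | step 14 | 3-aryl-4-methoxy-6-methyl-2-pyranone, C7 acetoxymethyl | CC(C)[C@H]1CC[C@H](C)c2c(OC)c(OC)c(COC(C)=O)c(-c3c(OC)cc(C)oc3=O)c21
F4 | step 14 | 3-aryl-4-methoxy-6-[(E)-4-methoxystyryl]-2-pyranone, C7 hydroxymethyl | CC(C)[C@H]1CC[C@H](C)c2c(OC)c(OC)c(CO)c(-c3c(OC)cc(/C=C/c4ccc(OC)cc4)oc3=O)c21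
F5 | step 14 | 3-aryl-4-methoxy-6-[(E)-4-methoxystyryl]-2-pyranone, C7 aldehyde | CC(C)[C@H]1CC[C@H](C)c2c(OC)c(OC)c(C=O)c(-c3c(OC)cc(/C=C/c4ccc(OC)cc4)oc3=O)c21
F6 | step 5 | (1R,4S)-1-isopropyl-4-methyl-1,2,3,4,5,6,7,8-octahydronaphthalene-5,6-diol, cis-diol, mixture at C5 and C6 | CC(C)[C@H]1CC[C@H](C)C2=C1CCC(O)C2O
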